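Cyclohexene numbering: C1 (bears the C7 ketone of prenylated ring A), C2 (ring B, whose enone arm ends in ring D), C3=C4(Me), C5, C6 (ring C). The C7 ketone and C3=C4 make a γ,δ-unsaturated ketone whose C4 is already linked to C1 through C5 and C6, so the route rests on a Claisen disconnection of C1–C2. A dihydropyran with the C7 enol oxygen on C4 contracts to the cyclohexene, forging C1–C2 and both new stereocentres at once. The precursor is the (2S,4S)-2-methyl-2-[(E)-styryl]-4,6-diaryl-3,4-dihydro-2H-pyran, with MOM ethers on rings A and C and benzoates on rings B and D.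

Key step: step 18

Remark on the chemistry: the enantiomer of the step 11 catalyst that delivers the S alcohol is fixed in a first run. The (S)-configured catalyst of step 14 is assumed to give the facial sense stated there (the antipode is used should a first run show the reverse). Dihydropyran atoms are numbered O1, C2 (Me and alkynyl or styryl), C3, C4 (ring C), C5, C6 (ring A). Rings B and D carry benzoates and not MOM ethers so that acid never meets free ring B and ring C phenols together next to the C7 ketone.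

Abbreviations: MOM = methoxymethyl; Bz = benzoyl; prenyl = 3-methylbut-2-en-1-yl; ArA = 2,4-bis(methoxymethoxy)-3-prenylphenyl (ring A); ArC = 2,4-bis(methoxymethoxy)phenyl (ring C).

Step 1
Reactants: 1 resorcinol
Product: 2 1,3-bis(methoxymethoxy)benzene
Conditions: NaH, MOMCl, DMF, 0 °C → rt
Reagents that add atoms: chloromethyl methyl ether, COCCl
Why: Williamson-type O-alkylation of both phenoxides gives the bis-acetal, which later directs lithiation and survives base and organometallic reagents.

Step 2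
Reactants: 2 1,3-bis(methoxymethoxy)benzene; 3 prenyl bromide
Product: 5 1,3-bis(methoxymethoxy)-2-prenylbenzene, via aryllithium 4 (not isolated)
Conditions: n-BuLi, THF, 0 °C → rt; CuI (10 mol%), 3, −78 °C → rt
Reagents that add atoms: none
Why: Directed ortho-metalation takes place at C2 between the two MOM ethers, and copper-catalysed SN2 allylation of the aryllithium with the primary allylic bromide installs the prenyl group without allylic transposition.

Step 3
Reactants: 2 1,3-bis(methoxymethoxy)benzene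
Product: 6 1-bromo-2,4-bis(methoxymethoxy)benzene
Conditions: NBS, MeCN, 0 °C → rt
Reagents that add atoms: N-bromosuccinimide, O=C1CCC(=O)N1Br
Why: Electrophilic aromatic bromination goes to C4, para to one acetal oxygen and ortho to the other, the most activated unhindered position of the 1,3-dialkoxyarene.

Step 4
Reactants: 6 1-bromo-2,4-bis(methoxymethoxy)benzene
Product: 9 [2,4-bis(methoxymethoxy)phenyl]boronic acid, via ring C aryllithium 7 (not isolated), via lithium triisopropoxyborate 8 (not isolated)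
Conditions: n-BuLi, THF, −78 °C; B(OiPr)3, −78 °C → rt; sat. aq. NH4Cl
Reagents that add atoms: triisopropyl borate, CC(C)OB(OC(C)C)OC(C)C; water, O
Why: Bromine–lithium exchange at −78 °C outruns any ortho-metalation, and trapping the aryllithium with the borate ester followed by mild hydrolysis is the standard borylation that keeps the acid-labile acetals.

Step 5
Reactants: 10 2,4-dihydroxyacetophenone
Product: 11 1-(2,4-dihydroxy-3-iodophenyl)ethan-1-one
Conditions: I2, HIO3, EtOH/H2O, 35 °C
Reagents that add atoms: iodine, II; iodic acid, OI(=O)=O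
Why: Oxidative electrophilic iodination (HIO3 returns all iodide to the electrophile) attacks C3, the position activated by both hydroxyls of the chelated resorcinol ketone, and any 5-iodo isomer is removed by crystallisation.

Step 6
Reactants: 11 1-(2,4-dihydroxy-3-iodophenyl)ethan-1-one
Product: 12 1-[3-iodo-2,4-bis(methoxymethoxy)phenyl]ethan-1-one
Conditions: NaH, MOMCl, DMF, 0 °C → rt
Reagents that add atoms: chloromethyl methyl ether, COCCl
Why: O-Alkylation of both phenoxides, the chelated 2-hydroxyl included, masks the phenols for the base-mediated condensation.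

Step 7
Reactants: 13 2,4-dihydroxybenzaldehyde
Product: 14 2,4-bis(methoxymethoxy)benzaldehyde
Conditions: NaH, MOMCl, DMF, 0 °C → rt
Reagents that add atoms: chloromethyl methyl ether, COCCl
Why: O-Alkylation of both phenoxides removes the acidic hydroxyls that would otherwise deactivate the aldehyde as a phenoxide in the condensation.

Step 8
Reactants: 12 1-[3-iodo-2,4-bis(methoxymethoxy)phenyl]ethan-1-one; 14 2,4-bis(methoxymethoxy)benzaldehyde
Product: 16 (E)-3-[2,4-bis(methoxymethoxy)phenyl]-1-[3-iodo-2,4-bis(methoxymethoxy)phenyl]prop-2-en-1-one, via aldol adduct 15 (not isolated)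
Conditions: KOH, EtOH/H2O, rt
Reagents that add atoms: none
Why: Claisen–Schmidt condensation, in which the ketone enolate adds to the non-enolisable aldehyde and the aldol dehydrates by E1cB to the conjugated (E)-enone, the thermodynamic alkene.

Step 9
Reactants: 16 (E)-3-[2,4-bis(methoxymethoxy)phenyl]-1-[3-iodo-2,4-bis(methoxymethoxy)phenyl]prop-2-en-1-one
Product: 17 (E)-3-(2,4-dihydroxyphenyl)-1-(2,4-dihydroxy-3-iodophenyl)prop-2-en-1-one
Conditions: 3 M aq. HCl, MeOH, 50 °C
Reagents that add atoms: none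
Why: Acid-catalysed methanolysis of the four aryl MOM acetals is safe at this stage because the fragment has neither a prenyl group nor a phenol placed to attack a saturated ketone.

Step 10
Reactants: 17 (E)-3-(2,4-dihydroxyphenyl)-1-(2,4-dihydroxy-3-iodophenyl)prop-2-en-1-one
Product: 18 (E)-3-[2,4-bis(benzoyloxy)phenyl]-1-[2,4-bis(benzoyloxy)-3-iodophenyl]prop-2-en-1-one
Conditions: Bz2O, DMAP (0.2 equiv), pyridine, rt → 40 °C
Reagents that add atoms: benzoic anhydride, O=C(OC(=O)c1ccccc1)c1ccccc1
Why: DMAP-catalysed O-acylation turns all four phenols, the chelated one beside iodine included, into benzoates, which resist dilute acid, stay inert in a neutral cross-coupling and at 150 °C, and fall to mild base at the end.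

Step 11
Reactants: 19 4-(trimethylsilyl)but-3-yn-2-one
Product: 21 (S)-3-methyl-1-(trimethylsilyl)hex-5-en-1-yn-3-ol, via diisopropyl borate ester 20 (not isolated)
Conditions: allyl-B(OiPr)2, 3,3′-Br2-BINOL (15 mol%, the enantiomer that gives the drawn configuration), PhMe/PhCF3, −35 °C; aq. NaHCO3
Reagents that add atoms: allyldiisopropoxyborane, C=CCB(OC(C)C)OC(C)C
Why: Chiral-diol-catalysed asymmetric allylboration of the methyl alkynyl ketone through a closed chair transition state delivers allyl to the Si face and sets the tertiary carbinol as S, and any minor enantiomer leaves after step 14 as a separable diastereomer.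

Step 12
Reactants: 21 (S)-3-methyl-1-(trimethylsilyl)hex-5-en-1-yn-3-ol
Product: 22 (S)-3-methyl-1-(trimethylsilyl)hex-5-en-1-yn-3-yl prop-2-enoate
Conditions: acryloyl chloride, Et3N, DMAP (cat.), CH2Cl2, 0 °C → rt
Reagents that add atoms: acryloyl chloride, C=CC(Cl)=O
Why: DMAP-catalysed O-acylation of the tertiary alcohol gives the acrylate needed for ring closure without touching the stereocentre.

Step 13
Reactants: 22 (S)-3-methyl-1-(trimethylsilyl)hex-5-en-1-yn-3-yl prop-2-enoate
Product: 23 (S)-6-methyl-6-[(trimethylsilyl)ethynyl]-5,6-dihydro-2H-pyran-2-one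
Conditions: second-generation Grubbs catalyst RuCl2(=CHPh)(SIMes)(PCy3) (5 mol%), CH2Cl2, 40 °C
Reagents that add atoms: none
Why: Ring-closing olefin metathesis joins the allyl and acrylate termini with loss of ethene to the six-membered unsaturated lactone, the hindered silylalkyne staying out of the metathesis.

Step 14
Reactants: 23 (S)-6-methyl-6-[(trimethylsilyl)ethynyl]-5,6-dihydro-2H-pyran-2-one; 9 [2,4-bis(methoxymethoxy)phenyl]boronic acid
Product: 24 (4S,6S)-4-ArC-6-methyl-6-[(trimethylsilyl)ethynyl]oxan-2-one (ring C cis to the alkyne)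
Conditions: 9 (2.5 equiv), [Rh(OH)(cod)]2 (1.5 mol%), (S)-BINAP (3.3 mol%), dioxane/H2O 10:1, 40 °C
Reagents that add atoms: none
Why: Hayashi–Miyaura conjugate addition, in which the aryl–rhodium species adds to C4 of the enoate syn to the slim alkynyl group and not syn to methyl (least 1,3-diaxial strain in the chair-like insertion) while (S)-BINAP, which gives S adducts of six-membered enones and enoates, reinforces this bias, so C4 is set as S.

Step 15
Reactants: 5 1,3-bis(methoxymethoxy)-2-prenylbenzene; 24 (4S,6S)-4-ArC-6-methyl-6-[(trimethylsilyl)ethynyl]oxan-2-one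
Product: 26 (3S,5S)-1-ArA-3-ArC-5-hydroxy-5-methyl-7-(trimethylsilyl)hept-6-yn-1-one (open form of the cyclic hemiketal), via ring A aryllithium 25 (not isolated)
Conditions: 5, n-BuLi, TMEDA, THF, 0 °C; then 24, −78 °C; sat. aq. NH4Cl
Reagents that add atoms: none
Why: Directed ortho-metalation beside a MOM ether gives the ring A aryllithium (the position between the acetals is blocked by prenyl), which adds once to the lactone carbonyl because the tetrahedral lithium alkoxide persists at −78 °C and the released aryl ketone is deactivated, both stereocentres being spectators.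

Step 16
Reactants: 26 (3S,5S)-1-ArA-3-ArC-5-hydroxy-5-methyl-7-(trimethylsilyl)hept-6-yn-1-one
Product: 28 (2S,4S)-6-ArA-4-ArC-2-ethynyl-2-methyl-3,4-dihydro-2H-pyran, via silylalkynyl dihydropyran 27 (not isolated)
Conditions: PPTS (10 mol%), PhMe, 4 Å MS, 70 °C; then K2CO3 (cat.), MeOH, rt
Reagents that add atoms: none
Why: Acid-catalysed cyclodehydration (6-exo-trig hemiketalisation of the tertiary hydroxyl onto the aryl ketone, then loss of water from the ring A-stabilised oxocarbenium ion) gives the conjugated cyclic enol ether with the C2–O bond intact, and carbonate-mediated methanolysis then removes the alkynyl silyl group, so C2 and C4 keep their configuration.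

Step 17
Reactants: 28 (2S,4S)-6-ArA-4-ArC-2-ethynyl-2-methyl-3,4-dihydro-2H-pyran; 18 (E)-3-[2,4-bis(benzoyloxy)phenyl]-1-[2,4-bis(benzoyloxy)-3-iodophenyl]prop-2-en-1-one
Product: 31 (2S,4S)-6-ArA-4-ArC-2-methyl-2-[(E)-2-{2,6-bis(benzoyloxy)-3-[(E)-3-(2,4-bis(benzoyloxy)phenyl)prop-2-enoyl]phenyl}ethenyl]-3,4-dihydro-2H-pyran (styryl cis to ring C), via alkenylzirconocene chloride 29 (not isolated), via alkenylzinc chloride 30 (not isolated)
Conditions: Cp2Zr(H)Cl, THF, rt; ZnCl2, 0 °C; then 18, Pd(PPh3)4 (5 mol%), rt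
Reagents that add atoms: none
Why: Syn hydrozirconation places zirconium on the terminal carbon and fixes the E-alkene, and transmetalation to zinc followed by a zerovalent-palladium Negishi coupling joins it to the doubly ortho-substituted aryl iodide under neutral conditions that spare the benzoates, the enone, the enol ether and the tertiary allylic ether.

Step 18
Reactants: 31 (2S,4S)-6-ArA-4-ArC-2-methyl-2-[(E)-2-{2,6-bis(benzoyloxy)-3-[(E)-3-(2,4-bis(benzoyloxy)phenyl)prop-2-enoyl]phenyl}ethenyl]-3,4-dihydro-2H-pyran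
Product: 32 ArA (1R,2S,6S)-2-{2,6-bis(benzoyloxy)-3-[(E)-3-(2,4-bis(benzoyloxy)phenyl)prop-2-enoyl]phenyl}-6-ArC-4-methylcyclohex-3-en-1-yl ketone (acyl cis to ring B, trans to ring C)
Conditions: PhMe (degassed), 2,6-lutidine (0.2 equiv), 150 °C, sealed tube
Reagents that add atoms: none
Why: Concerted suprafacial [3,3] sigmatropic (Claisen) shift of the cyclic allyl vinyl ether C5=C6–O1–C2–CH=CH(ring B): the O1–C2 bond breaks as pyran C5 bonds to the styryl carbon, and release of the C7 aryl ketone makes the step irreversible. The closest known reaction type is the thermal Claisen ring contraction of 2-alkenyl-3,4-dihydro-2H-pyrans to 4-acylcyclohexenes. The cyclohexene closes through the pericyclic C1–C2 bond formation itself, and because pyran C2 and C5 are already tied through C3–C4 the six-atom array can only be a boat (bicyclo[2.2.2]octane-like), no chair being reachable. C1 is set by the face of the enol ether that carries the styryl arm (fixed by the 2S centre) and C2 by the E geometry of the styryl bond held in that boat, so acyl and ring B end up cis, while the 4S centre (ring C cis to the styryl group) places ring C trans to the acyl group. The step needs complete suprafacial transfer with no heterolysis of the tertiary allylic C–O bond, and the electron-poor benzoylated ring B, the non-polar solvent and the acid scavenger keep the shift concerted.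

Step 19
Reactants: 32 ArA (1R,2S,6S)-2-{2,6-bis(benzoyloxy)-3-[(E)-3-(2,4-bis(benzoyloxy)phenyl)prop-2-enoyl]phenyl}-6-ArC-4-methylcyclohex-3-en-1-yl ketone
Product: 33 2,4-dihydroxy-3-prenylphenyl (1R,2S,6S)-2-{2,6-bis(benzoyloxy)-3-[(E)-3-(2,4-bis(benzoyloxy)phenyl)prop-2-enoyl]phenyl}-6-(2,4-dihydroxyphenyl)-4-methylcyclohex-3-en-1-yl ketone
Conditions: HCl (1.25 M in MeOH), THF, 0 °C → rt
Reagents that add atoms: none
Why: Acid-catalysed methanolysis removes the four MOM acetals of rings A and C while the benzoates keep both ortho-oxygens of ring B masked, so ring B cannot join ring C in a bicyclic ketal at C7, and the mild conditions customary for prenylated chalcones leave the prenyl group open-chain.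

Step 20
Reactants: 33 2,4-dihydroxy-3-prenylphenyl (1R,2S,6S)-2-{2,6-bis(benzoyloxy)-3-[(E)-3-(2,4-bis(benzoyloxy)phenyl)prop-2-enoyl]phenyl}-6-(2,4-dihydroxyphenyl)-4-methylcyclohex-3-en-1-yl ketone
Product: 34 the target, 2,4-dihydroxy-3-prenylphenyl (1R,2S,6S)-2-{3-[(E)-3-(2,4-dihydroxyphenyl)prop-2-enoyl]-2,6-dihydroxyphenyl}-6-(2,4-dihydroxyphenyl)-4-methylcyclohex-3-en-1-yl ketone
Conditions: K2CO3 (0.5 equiv), MeOH (degassed), 0 °C → rt; aq. NH4Cl
Reagents that add atoms: none
Why: Carbonate-mediated transesterification (methanolysis) of the four aryl benzoates frees rings B and D without acid, and the phenoxide-deactivated C7 ketone should not enolise under this mild base, so C1, C2 and C6 are kept.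

Compound list
1 | resorcinol | Oc1cccc(O)c1 | starting material
2 | 1,3-bis(methoxymethoxy)benzene | COCOc1cccc(OCOC)c1 | intermediate
3 | prenyl bromide (1-bromo-3-methylbut-2-ene) | CC(C)=CCBr | starting material
4 | [2,6-bis(methoxymethoxy)phenyl]lithium | [Li]c1c(OCOC)cccc1OCOC | intermediate
5 | 1,3-bis(methoxymethoxy)-2-(3-methylbut-2-en-1-yl)benzene | CC(C)=CCc1c(OCOC)cccc1OCOC | intermediate
6 | 1-bromo-2,4-bis(methoxymethoxy)benzene | COCOc1ccc(Br)c(OCOC)c1 | intermediate
7 | [2,4-bis(methoxymethoxy)phenyl]lithium | [Li]c1ccc(OCOC)cc1OCOC | intermediate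
8 | lithium [2,4-bis(methoxymethoxy)phenyl]tris(propan-2-yloxy)borate | [Li+].CC(C)O[B-](OC(C)C)(OC(C)C)c1ccc(OCOC)cc1OCOC | intermediate
9 | [2,4-bis(methoxymethoxy)phenyl]boronic acid | OB(O)c1ccc(OCOC)cc1OCOC | intermediate
10 | 2,4-dihydroxyacetophenone | CC(=O)c1ccc(O)cc1O | starting material
11 | 1-(2,4-dihydroxy-3-iodophenyl)ethan-1-one | CC(=O)c1ccc(O)c(I)c1O | intermediate
12 | 1-[3-iodo-2,4-bis(methoxymethoxy)phenyl]ethan-1-one | CC(=O)c1ccc(OCOC)c(I)c1OCOC | intermediate
13 | 2,4-dihydroxybenzaldehyde | O=Cc1ccc(O)cc1O | starting material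
14 | 2,4-bis(methoxymethoxy)benzaldehyde | O=Cc1ccc(OCOC)cc1OCOC | intermediate
15 | 3-[2,4-bis(methoxymethoxy)phenyl]-3-hydroxy-1-[3-iodo-2,4-bis(methoxymethoxy)phenyl]propan-1-one (racemic aldol) | O=C(CC(O)c1ccc(OCOC)cc1OCOC)c1ccc(OCOC)c(I)c1OCOC | intermediate
16 | (E)-3-[2,4-bis(methoxymethoxy)phenyl]-1-[3-iodo-2,4-bis(methoxymethoxy)phenyl]prop-2-en-1-one | O=C(/C=C/c1ccc(OCOC)cc1OCOC)c1ccc(OCOC)c(I)c1OCOC | intermediate
17 | (E)-3-(2,4-dihydroxyphenyl)-1-(2,4-dihydroxy-3-iodophenyl)prop-2-en-1-one | O=C(/C=C/c1ccc(O)cc1O)c1ccc(O)c(I)c1O | intermediate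
18 | (E)-3-[2,4-bis(benzoyloxy)phenyl]-1-[2,4-bis(benzoyloxy)-3-iodophenyl]prop-2-en-1-one | O=C(/C=C/c1ccc(OC(=O)c2ccccc2)cc1OC(=O)c1ccccc1)c1ccc(OC(=O)c2ccccc2)c(I)c1OC(=O)c1ccccc1 | intermediate
19 | 4-(trimethylsilyl)but-3-yn-2-one | CC(=O)C#C[Si](C)(C)C | starting material
20 | diisopropyl (S)-3-methyl-1-(trimethylsilyl)hex-5-en-1-yn-3-yl borate | C=CC[C@](C)(OB(OC(C)C)OC(C)C)C#C[Si](C)(C)C | intermediate
21 | (S)-3-methyl-1-(trimethylsilyl)hex-5-en-1-yn-3-ol | C=CC[C@](C)(O)C#C[Si](C)(C)C | intermediate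
22 | (S)-3-methyl-1-(trimethylsilyl)hex-5-en-1-yn-3-yl prop-2-enoate | C=CC(=O)O[C@@](C)(CC=C)C#C[Si](C)(C)C | intermediate
23 | (S)-6-methyl-6-[(trimethylsilyl)ethynyl]-5,6-dihydro-2H-pyran-2-one | O=C1C=CC[C@@](C)(C#C[Si](C)(C)C)O1 | intermediate
24 | (4S,6S)-4-[2,4-bis(methoxymethoxy)phenyl]-6-methyl-6-[(trimethylsilyl)ethynyl]oxan-2-one | O=C1C[C@@H](c2ccc(OCOC)cc2OCOC)C[C@@](C)(C#C[Si](C)(C)C)O1 | intermediate
25 | [2,4-bis(methoxymethoxy)-3-(3-methylbut-2-en-1-yl)phenyl]lithium | [Li]c1ccc(OCOC)c(CC=C(C)C)c1OCOC | intermediate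
26 | (3S,5S)-3-[2,4-bis(methoxymethoxy)phenyl]-1-[2,4-bis(methoxymethoxy)-3-prenylphenyl]-5-hydroxy-5-methyl-7-(trimethylsilyl)hept-6-yn-1-one | CC(C)=CCc1c(OCOC)ccc(C(=O)C[C@@H](c2ccc(OCOC)cc2OCOC)C[C@](C)(O)C#C[Si](C)(C)C)c1OCOC | intermediate
27 | (2S,4S)-4-[2,4-bis(methoxymethoxy)phenyl]-6-[2,4-bis(methoxymethoxy)-3-prenylphenyl]-2-methyl-2-[(trimethylsilyl)ethynyl]-3,4-dihydro-2H-pyran | CC(C)=CCc1c(OCOC)ccc(C2=C[C@@H](c3ccc(OCOC)cc3OCOC)C[C@@](C)(C#C[Si](C)(C)C)O2)c1OCOC | intermediate
28 | (2S,4S)-4-[2,4-bis(methoxymethoxy)phenyl]-6-[2,4-bis(methoxymethoxy)-3-prenylphenyl]-2-ethynyl-2-methyl-3,4-dihydro-2H-pyran | CC(C)=CCc1c(OCOC)ccc(C2=C[C@@H](c3ccc(OCOC)cc3OCOC)C[C@@](C)(C#C)O2)c1OCOC | intermediate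
29 | chlorobis(cyclopentadienyl)[(E)-2-{(2S,4S)-4-ArC-6-ArA-2-methyl-3,4-dihydro-2H-pyran-2-yl}ethenyl]zirconium | CC(C)=CCc1c(OCOC)ccc(C2=C[C@@H](c3ccc(OCOC)cc3OCOC)C[C@@](C)(/C=C/[Zr](Cl)(C3C=CC=C3)C3C=CC=C3)O2)c1OCOC | intermediate
30 | chloro[(E)-2-{(2S,4S)-4-ArC-6-ArA-2-methyl-3,4-dihydro-2H-pyran-2-yl}ethenyl]zinc | CC(C)=CCc1c(OCOC)ccc(C2=C[C@@H](c3ccc(OCOC)cc3OCOC)C[C@@](C)(/C=C/[Zn]Cl)O2)c1OCOC | intermediate
31 | (2S,4S)-6-ArA-4-ArC-2-methyl-2-[(E)-2-{2,6-bis(benzoyloxy)-3-[(E)-3-(2,4-bis(benzoyloxy)phenyl)prop-2-enoyl]phenyl}ethenyl]-3,4-dihydro-2H-pyran | CC(C)=CCc1c(OCOC)ccc(C2=C[C@@H](c3ccc(OCOC)cc3OCOC)C[C@@](C)(/C=C/c3c(OC(=O)c4ccccc4)ccc(C(=O)/C=C/c4ccc(OC(=O)c5ccccc5)cc4OC(=O)c4ccccc4)c3OC(=O)c3ccccc3)O2)c1OCOC | intermediate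
32 | ArA (1R,2S,6S)-2-{2,6-bis(benzoyloxy)-3-[(E)-3-(2,4-bis(benzoyloxy)phenyl)prop-2-enoyl]phenyl}-6-ArC-4-methylcyclohex-3-en-1-yl ketone | CC(C)=CCc1c(OCOC)ccc(C(=O)[C@H]2[C@@H](c3c(OC(=O)c4ccccc4)ccc(C(=O)/C=C/c4ccc(OC(=O)c5ccccc5)cc4OC(=O)c4ccccc4)c3OC(=O)c3ccccc3)C=C(C)C[C@@H]2c2ccc(OCOC)cc2OCOC)c1OCOC | intermediate
33 | 2,4-dihydroxy-3-prenylphenyl (1R,2S,6S)-2-{2,6-bis(benzoyloxy)-3-[(E)-3-(2,4-bis(benzoyloxy)phenyl)prop-2-enoyl]phenyl}-6-(2,4-dihydroxyphenyl)-4-methylcyclohex-3-en-1-yl ketone | CC(C)=CCc1c(O)ccc(C(=O)[C@H]2[C@@H](c3c(OC(=O)c4ccccc4)ccc(C(=O)/C=C/c4ccc(OC(=O)c5ccccc5)cc4OC(=O)c4ccccc4)c3OC(=O)c3ccccc3)C=C(C)C[C@@H]2c2ccc(O)cc2O)c1O | intermediate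
34 | CNP0186421.2, 2,4-dihydroxy-3-prenylphenyl (1R,2S,6S)-2-{3-[(E)-3-(2,4-dihydroxyphenyl)prop-2-enoyl]-2,6-dihydroxyphenyl}-6-(2,4-dihydroxyphenyl)-4-methylcyclohex-3-en-1-yl ketone | CC(C)=CCc1c(O)ccc(C(=O)[C@H]2[C@@H](c3c(O)ccc(C(=O)/C=C/c4ccc(O)cc4O)c3O)C=C(C)C[C@@H]2c2ccc(O)cc2O)c1O | target

Total step count: 20. Longest linear sequence: 10 steps (steps 11–20 from 19; the ring C branch through steps 1, 3, 4 and 14–20 is equally long).

Steps most likely to fail

1. Step 18 (the key step). The tertiary allylic C–O bond may break heterolytically before C1–C2 forms, so that the ion pair recombines without stereochemical transfer or eliminates to a triene, or the shift may be too slow at the styryl carbon, which carries a 2,6-disubstituted aryl group. The fallback for step 18 sets out from 31: zerovalent palladium (Pd2(dba)3, dppe, THF, 40 °C) would ionise the allylic enol ether to a π-allyl complex that carries its own enolate. Closure of the enolate carbon onto the styryl terminus, anti to the metal, is a Tsuji–Trost O-to-C allyl transfer of an allyl vinyl ether (closure at the quaternary terminus would need a cyclobutane). Ionisation and attack both go with inversion, so the new bond should form on the allyl face that the oxygen left, as in the thermal shift, and this fallback comes back to the route at 32. It makes no compound outside the route, which the entry F0 records.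

2. Step 17. Oxidative addition and transmetalation may be slow at the doubly ortho-substituted iodide, and the zinc halide may ionise the tertiary allylic ether and erode its configuration. The fallback for step 17 sets out from 28: Cp2Zr(H)Cl-catalysed hydroboration with pinacolborane (Et3N, CH2Cl2, rt) would give the isolable alkenylboronate (2S,4S)-4-[2,4-bis(methoxymethoxy)phenyl]-6-[2,4-bis(methoxymethoxy)-3-prenylphenyl]-2-methyl-2-[(E)-2-(4,4,5,5-tetramethyl-1,3,2-dioxaborolan-2-yl)ethenyl]-3,4-dihydro-2H-pyran F1. A Suzuki–Miyaura coupling of F1 with 18 under anhydrous fluoride activation (Pd(PPh3)4, CsF, THF, 50 °C) needs no zinc halide and spares the benzoates, and this fallback comes back to the route at 31.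

3. Step 14. Facial selectivity at C4 may be poor if catalyst and lactone do not cooperate, and the electron-rich boronic acid may protodeboronate before it transmetalates. The fallback for step 14 sets out from 6: magnesium insertion (Mg, THF) would give the Grignard reagent [2,4-bis(methoxymethoxy)phenyl]magnesium bromide F2. The CuBr·SMe2-catalysed conjugate addition of F2 to 23 (THF, −40 °C; aq. NH4Cl) is governed by the lactone alone (aryl enters syn to the alkynyl group), and this fallback comes back to the route at 24 once the minor trans isomer is removed by chromatography.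

Further compounds
F0 | step 18 | none | none
F1 | step 17 | (2S,4S)-4-[2,4-bis(methoxymethoxy)phenyl]-6-[2,4-bis(methoxymethoxy)-3-prenylphenyl]-2-methyl-2-[(E)-2-(4,4,5,5-tetramethyl-1,3,2-dioxaborolan-2-yl)ethenyl]-3,4-dihydro-2H-pyran | CC(C)=CCc1c(OCOC)ccc(C2=C[C@@H](c3ccc(OCOC)cc3OCOC)C[C@@](C)(/C=C/B3OC(C)(C)C(C)(C)O3)O2)c1OCOC
F2 | step 14 | [2,4-bis(methoxymethoxy)phenyl]magnesium bromide | Br[Mg]c1ccc(OCOC)cc1OCOC
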